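A direct plan would make the enol triflate A1 of the O-pivaloyl ring ketone and attach the enynol A2 to it by Sonogashira coupling, giving the allylic alcohol A3.
It would turn A3 into the phosphonium salt A4 and close the C10=C11 alkene (chain numbered from the CH2OH carbon, C1, to the ring-bound alkyne carbon, C15) by Wittig olefination with the trienal ester A5.
A5 would come from an orthoester Claisen rearrangement and a formyl-ylide olefination, and a hydride reduction would finish.
Its weakest step would be the Wittig union: a semi-stabilised allylic ylide would give E/Z mixtures at C10=C11 and could erode C12=C13, in a light-sensitive hexaenyne that is hard to purify.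
The second would be the bromination and phosphonium salt formation on A3: the enynyl allylic bromide would be labile and open to SN2′ attack and loss of geometry.
The third would be the Claisen rearrangement toward A5: run hot with acid beside an allylic acetal, it would leave the C4=C5 geometry to a chair preference alone.

The new plan cuts the three C–CH3 bonds at C4, C9 and C13 and the sp2–sp2 single bonds C11–C12, C7–C8 and C5–C6. Each trisubstituted alkene R–C(CH3)=CH–R′, with CH3 cis to R′, is read as the syn-methylmetalation product of a terminal alkyne; because C12=C13 adjoins the C14≡C15 triple bond, its precursor is a ring-bound buta-1,3-diyne, available from a diynyl anion and the ring ketone. In one operation, zirconium-catalysed methylalumination and palladium-catalysed alkenyl–alkenyl coupling install a methyl branch, fix an E-alkene and forge a chain bond with retention. No ylide, allylic halide or sigmatropic step remains, and every alkene geometry follows from mechanism.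

Key step: step 5

Remark: ring atoms are primed, from C1′ (alkynyl) through C2′ (methyl) and C4′ (carbinol) to C6′ (gem-dimethyl); the systematic names of intermediates use their own locants. Steps 5 to 8 would be run under argon with exclusion of light.

Step 1
Reactants: 1 (4R,6R)-4-hydroxy-2,2,6-trimethylcyclohexan-1-one (actinol); 2 1,4-bis(trimethylsilyl)buta-1,3-diyne
Product: 4 (4R,6R)-2,2,6-trimethyl-1-[4-(trimethylsilyl)buta-1,3-diyn-1-yl]cyclohexane-1,4-diol, via lithium silyldiynide 3 (not isolated)
Conditions: 2 (2.3 equiv), MeLi·LiBr (2.2 equiv), THF, 0 °C → rt; then 1, −78 → 0 °C; sat. aq. NH4Cl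
Reagents that add atoms: none
Why: 1,2-Addition of a lithium acetylide to a ketone: silicon–lithium exchange on 2 gives the monolithio diyne, whose first equivalent deprotonates the C4′ hydroxyl and whose second adds to the hindered carbonyl; the new C1′ carbinol centre forms as an epimer mixture that is erased in step 2, and C4′ is not touched.

Step 2
Reactants: 4 (4R,6R)-2,2,6-trimethyl-1-[4-(trimethylsilyl)buta-1,3-diyn-1-yl]cyclohexane-1,4-diol
Product: 6 (1R)-3,5,5-trimethyl-4-[4-(trimethylsilyl)buta-1,3-diyn-1-yl]cyclohex-3-en-1-yl acetate, via monoacetate 5 (not isolated)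
Conditions: Ac2O (1.2 equiv), pyridine, rt; evaporate; POCl3 (3 equiv), pyridine, 90 °C; ice, aq. NaHCO3
Reagents that add atoms: acetic anhydride, CC(=O)OC(C)=O
Why: Chemoselective acetylation of the secondary hydroxyl followed by POCl3–pyridine dehydration of the tertiary ethynyl carbinol (elimination through the dichlorophosphate): the only β-hydrogen sits on C2′ because C6′ is quaternary, so both C1′ epimers should converge on the tetrasubstituted C1′=C2′ alkene, the C2′ methine centre is erased on purpose, and the acetate keeps the C4′ oxygen from being phosphorylated or from bridging to C1′.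

Step 3
Reactants: 6 (1R)-3,5,5-trimethyl-4-[4-(trimethylsilyl)buta-1,3-diyn-1-yl]cyclohex-3-en-1-yl acetate
Product: 7 (1R)-4-(buta-1,3-diyn-1-yl)-3,5,5-trimethylcyclohex-3-en-1-ol
Conditions: K2CO3 (0.5 equiv), MeOH–THF (1:1), 0 °C → rt; used at once in step 5
Reagents that add atoms: none
Why: Methoxide-mediated methanolysis cleaves the acetate by transesterification and the alkynyl C–Si bond by protodesilylation in one operation, which frees the hydroxyl and the terminal diyne without touching the enediyne or the C4′ centre.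

Step 4
Reactants: 8 (E)-1,2-dichloroethene; 9 ethynyltrimethylsilane
Product: 10 (E)-(4-chlorobut-3-en-1-yn-1-yl)trimethylsilane
Conditions: 8 (5 equiv), Pd(PPh3)4 (5 mol %), CuI (10 mol %), n-BuNH2 (1.5 equiv), Et2O, rt
Reagents that add atoms: none
Why: Sonogashira coupling of a vinyl chloride: with 8 in excess only one C–Cl bond should react, and since oxidative addition and reductive elimination go with retention the E geometry of 8 becomes the C10=C11 geometry of 10.

Step 5
Reactants: 7 (1R)-4-(buta-1,3-diyn-1-yl)-3,5,5-trimethylcyclohex-3-en-1-ol; 10 (E)-(4-chlorobut-3-en-1-yn-1-yl)trimethylsilane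
Product: 12 (1R)-3,5,5-trimethyl-4-[(3E,5E)-3-methyl-8-(trimethylsilyl)octa-3,5-diene-1,7-diyn-1-yl]cyclohex-3-en-1-ol, via alkenylalane 11 (not isolated)
Conditions: Me3Al (3.0 equiv), Cp2ZrCl2 (0.5 equiv), CH2Cl2, −20 °C → rt; evaporate; THF, ZnCl2 (0.5 equiv), 10 (1.2 equiv), Pd(P(t-Bu)3)2 (3 mol %), rt; aq. potassium sodium tartrate
Reagents that add atoms: trimethylaluminium, C[Al](C)C
Why: Zirconium-catalysed methylalumination followed by Negishi alkenyl–alkenyl coupling: a methylzirconocene species activated by Me3Al adds methyl and metal syn across the terminal C12≡C13 triple bond through a four-centre transition state, methyl going to the internal carbon C13 and the metal, after exchange to aluminium, to C12, so that aluminium is cis to the new methyl and trans to the C14≡C15 alkyne. The closest known reaction type is the methylalumination of terminal alkynes, 1-substituted buta-1,3-diynes and enynes included, with cross-coupling of the alkenylalane in the same flask under palladium and zinc catalysis. No ring is closed and no stereocentre is formed; the elements under control are the C12=C13 geometry, fixed as E by the syn addition, and the C10=C11 geometry, carried over from 10 because oxidative addition, transmetalation and reductive elimination all go with retention at sp2 carbon. The step needs site selectivity between the two triple bonds and regioselectivity within the terminal one: the internal C14≡C15 bond is shielded by the C2′ methyl and the C6′ gem-dimethyl group and internal alkynes insert far more slowly, while the preference of the bulky metal for the unsubstituted terminus C12 secures the regiochemistry. The C4′ hydroxyl is masked in the flask as its dimethylaluminium alkoxide by the first equivalent of Me3Al and is released on work-up, so the carbinol centre is untouched.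

Step 6
Reactants: 12 (1R)-3,5,5-trimethyl-4-[(3E,5E)-3-methyl-8-(trimethylsilyl)octa-3,5-diene-1,7-diyn-1-yl]cyclohex-3-en-1-ol
Product: 13 (1R)-3,5,5-trimethyl-4-[(3E,5E)-3-methylocta-3,5-diene-1,7-diyn-1-yl]cyclohex-3-en-1-ol
Conditions: K2CO3 (0.3 equiv), MeOH–THF (1:1), rt; used at once in step 8
Reagents that add atoms: none
Why: Protodesilylation of the alkynylsilane by methoxide frees the C8–H terminal alkyne for the second carbometalation and leaves the dienediyne geometry and the free hydroxyl unchanged.

Step 7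
Reactants: 14 pent-4-yn-1-ol; 8 (E)-1,2-dichloroethene
Product: 16 (4E,6E)-7-chloro-4-methylhepta-4,6-dien-1-ol, via alkenylalane 15 (not isolated)
Conditions: Me3Al (3.0 equiv), Cp2ZrCl2 (0.25 equiv), CH2Cl2, 0 °C → rt; evaporate; THF, ZnCl2 (0.5 equiv), 8 (6 equiv), Pd(PPh3)4 (5 mol %), rt; aq. potassium sodium tartrate
Reagents that add atoms: trimethylaluminium, C[Al](C)C
Why: Zirconium-catalysed methylalumination of the terminal alkyne (syn addition, methyl to C4, aluminium to C5, hydroxyl masked as its aluminium alkoxide) followed by Negishi coupling with excess 8, which should react at one C–Cl bond with retention, so that the C4=C5 and C6=C7 alkenes are both E.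

Step 8
Reactants: 13 (1R)-3,5,5-trimethyl-4-[(3E,5E)-3-methylocta-3,5-diene-1,7-diyn-1-yl]cyclohex-3-en-1-ol; 16 (4E,6E)-7-chloro-4-methylhepta-4,6-dien-1-ol
Product: 19 (4E,6E,8E,10E,12E)-15-[(4R)-4-hydroxy-2,6,6-trimethylcyclohex-1-en-1-yl]-4,9,13-trimethylpentadeca-4,6,8,10,12-pentaen-14-yn-1-ol, via alkenylalane 17 (not isolated), via aluminium alkoxide 18 (not isolated)
Conditions: 13, Me3Al (3.0 equiv), Cp2ZrCl2 (0.5 equiv), CH2Cl2, −20 °C → rt; evaporate; THF, ZnCl2 (0.5 equiv); add 18 [from 16 (1.3 equiv), Me3Al (1.3 equiv), THF, 0 °C], Pd2(dba)3 (2.5 mol %), XPhos (10 mol %), 40 °C; aq. potassium sodium tartrate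
Reagents that add atoms: trimethylaluminium, C[Al](C)C
Why: Zirconium-catalysed methylalumination of the terminal C8≡C9 triple bond (syn, methyl to C9, aluminium to C8, the hindered internal C14≡C15 bond staying inert) followed by Negishi alkenyl–alkenyl coupling with the chlorodiene, whose hydroxyl is masked as alkoxide 18 so that it cannot protonate the alkenyl–metal bond; the electron-rich biarylphosphine should let zerovalent palladium insert into the alkenyl C–Cl bond, and all sp2 centres react with retention, which should give the all-E pentaene with both hydroxyls free after work-up.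

## Compound list

1 | (4R,6R)-4-hydroxy-2,2,6-trimethylcyclohexan-1-one (actinol) | O=C1C(C)(C)C[C@H](O)C[C@H]1C | starting material
2 | 1,4-bis(trimethylsilyl)buta-1,3-diyne | C[Si](C)(C)C#CC#C[Si](C)(C)C | starting material
3 | lithium 4-(trimethylsilyl)buta-1,3-diyn-1-ide | [Li]C#CC#C[Si](C)(C)C | intermediate (not isolated)
4 | (4R,6R)-2,2,6-trimethyl-1-[4-(trimethylsilyl)buta-1,3-diyn-1-yl]cyclohexane-1,4-diol (C1 epimers) | OC1(C#CC#C[Si](C)(C)C)C(C)(C)C[C@H](O)C[C@H]1C | intermediate
5 | (1R,5R)-4-hydroxy-3,3,5-trimethyl-4-[4-(trimethylsilyl)buta-1,3-diyn-1-yl]cyclohexyl acetate (C4 epimers) | OC1(C#CC#C[Si](C)(C)C)C(C)(C)C[C@H](OC(C)=O)C[C@H]1C | intermediate (not isolated)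
6 | (1R)-3,5,5-trimethyl-4-[4-(trimethylsilyl)buta-1,3-diyn-1-yl]cyclohex-3-en-1-yl acetate | CC1=C(C#CC#C[Si](C)(C)C)C(C)(C)C[C@H](OC(C)=O)C1 | intermediate
7 | (1R)-4-(buta-1,3-diyn-1-yl)-3,5,5-trimethylcyclohex-3-en-1-ol | CC1=C(C#CC#C)C(C)(C)C[C@H](O)C1 | intermediate
8 | (E)-1,2-dichloroethene | Cl/C=C/Cl | starting material
9 | ethynyltrimethylsilane | C#C[Si](C)(C)C | starting material
10 | (E)-(4-chlorobut-3-en-1-yn-1-yl)trimethylsilane | Cl/C=C/C#C[Si](C)(C)C | intermediate
11 | dimethyl{(E)-2-methyl-4-[(4R)-4-(dimethylalumanyloxy)-2,6,6-trimethylcyclohex-1-en-1-yl]but-1-en-3-yn-1-yl}alumane | CC1=C(C#C/C(C)=C/[Al](C)C)C(C)(C)C[C@H](O[Al](C)C)C1 | intermediate (not isolated)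
12 | (1R)-3,5,5-trimethyl-4-[(3E,5E)-3-methyl-8-(trimethylsilyl)octa-3,5-diene-1,7-diyn-1-yl]cyclohex-3-en-1-ol | CC1=C(C#C/C(C)=C/C=C/C#C[Si](C)(C)C)C(C)(C)C[C@H](O)C1 | intermediate
13 | (1R)-3,5,5-trimethyl-4-[(3E,5E)-3-methylocta-3,5-diene-1,7-diyn-1-yl]cyclohex-3-en-1-ol | CC1=C(C#C/C(C)=C/C=C/C#C)C(C)(C)C[C@H](O)C1 | intermediate
14 | pent-4-yn-1-ol | C#CCCCO | starting material
15 | dimethyl[(E)-5-(dimethylalumanyloxy)-2-methylpent-1-en-1-yl]alumane | C[Al](C)/C=C(\C)CCCO[Al](C)C | intermediate (not isolated)
16 | (4E,6E)-7-chloro-4-methylhepta-4,6-dien-1-ol | OCCC/C(C)=C/C=C/Cl | intermediate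
17 | dimethyl{(1E,3E,5E)-2,6-dimethyl-8-[(4R)-4-(dimethylalumanyloxy)-2,6,6-trimethylcyclohex-1-en-1-yl]octa-1,3,5-trien-7-yn-1-yl}alumane | CC1=C(C#C/C(C)=C/C=C/C(C)=C/[Al](C)C)C(C)(C)C[C@H](O[Al](C)C)C1 | intermediate (not isolated)
18 | dimethyl{[(4E,6E)-7-chloro-4-methylhepta-4,6-dien-1-yl]oxy}alumane | C[Al](C)OCCC/C(C)=C/C=C/Cl | intermediate (not isolated)
19 | (4E,6E,8E,10E,12E)-15-[(4R)-4-hydroxy-2,6,6-trimethylcyclohex-1-en-1-yl]-4,9,13-trimethylpentadeca-4,6,8,10,12-pentaen-14-yn-1-ol | CC1=C(C#C/C(C)=C/C=C/C(C)=C/C=C/C=C(\C)CCCO)C(C)(C)C[C@H](O)C1 | target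

Total step count: 8 (steps 4 and 7 make the two coupling partners).
Longest linear sequence: 6 steps (1, 2, 3, 5, 6, 8) from 1.

Steps most likely to fail

Step 5. The alkenylalane may be lost to protonolysis or homocoupling while oxidative addition of the chloroenyne is slow, and the terminal diyne tolerates only short contact with the Lewis acidic medium. The fallback would set out from 7: alane 11 would be quenched with iodine to give (1R)-4-[(E)-4-iodo-3-methylbut-3-en-1-yn-1-yl]-3,5,5-trimethylcyclohex-3-en-1-ol F1. Stille coupling of F1 with an excess of commercial (E)-1,2-bis(tributylstannyl)ethene (Pd2(dba)3, AsPh3) would give the dienylstannane (1R)-3,5,5-trimethyl-4-[(3E,5E)-3-methyl-6-(tributylstannyl)hexa-3,5-dien-1-yn-1-yl]cyclohex-3-en-1-ol F2. Iododestannylation (I2, 0 °C) would give (1R)-4-[(3E,5E)-6-iodo-3-methylhexa-3,5-dien-1-yn-1-yl]-3,5,5-trimethylcyclohex-3-en-1-ol F3, and Sonogashira coupling of F3 with 9 (Pd(PPh3)4, CuI, n-BuNH2) would come back to the route at 12.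

Step 8. Oxidative addition into the unactivated chlorodiene may be slower than decay of the polyenylalane by protonolysis, homocoupling or loss of geometry on warming. The fallback would reverse the polarity of the union. Setting out from 13, alane 17 would be quenched with iodine to give (1R)-4-[(3E,5E,7E)-8-iodo-3,7-dimethylocta-3,5,7-trien-1-yn-1-yl]-3,5,5-trimethylcyclohex-3-en-1-ol F4. Setting out from 14, alane 15 would give (E)-5-iodo-4-methylpent-4-en-1-ol F5 with iodine, and Stille coupling of F5 with excess (E)-1,2-bis(tributylstannyl)ethene would give (4E,6E)-4-methyl-7-(tributylstannyl)hepta-4,6-dien-1-ol F6. Stille coupling of F4 with F6 (Pd2(dba)3, AsPh3, CuI, DMF, rt) would come back at the target 19.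

Step 2. The tertiary dichlorophosphate may ionise and be captured by chloride as propargylic or allenic chlorides, or the epimer that lacks an antiperiplanar C2′–H may eliminate incompletely. The fallback would form the ring alkene before the C1′–C15 bond. Setting out from 1, hydrazine hydrate would give (1R,5R)-4-hydrazinylidene-3,3,5-trimethylcyclohexan-1-ol F7, and iodine with tetramethylguanidine (Barton vinyl iodide synthesis) would give (1R)-4-iodo-3,5,5-trimethylcyclohex-3-en-1-ol F8. Sonogashira coupling of F8 (Pd(PPh3)4, CuI, Et3N) with buta-1,3-diyn-1-yl(trimethyl)silane F9, made from 2 with MeLi·LiBr and then water, would give (1R)-3,5,5-trimethyl-4-[4-(trimethylsilyl)buta-1,3-diyn-1-yl]cyclohex-3-en-1-ol F10. K2CO3 in methanol would then come back to the route at 7.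

## Further compounds

F1 | step 5 | (1R)-4-[(E)-4-iodo-3-methylbut-3-en-1-yn-1-yl]-3,5,5-trimethylcyclohex-3-en-1-ol | CC1=C(C#C/C(C)=C/I)C(C)(C)C[C@H](O)C1
F2 | step 5 | (1R)-3,5,5-trimethyl-4-[(3E,5E)-3-methyl-6-(tributylstannyl)hexa-3,5-dien-1-yn-1-yl]cyclohex-3-en-1-ol | CC1=C(C#C/C(C)=C/C=C/[Sn](CCCC)(CCCC)CCCC)C(C)(C)C[C@H](O)C1
F3 | step 5 | (1R)-4-[(3E,5E)-6-iodo-3-methylhexa-3,5-dien-1-yn-1-yl]-3,5,5-trimethylcyclohex-3-en-1-ol | CC1=C(C#C/C(C)=C/C=C/I)C(C)(C)C[C@H](O)C1
F4 | step 8 | (1R)-4-[(3E,5E,7E)-8-iodo-3,7-dimethylocta-3,5,7-trien-1-yn-1-yl]-3,5,5-trimethylcyclohex-3-en-1-ol | CC1=C(C#C/C(C)=C/C=C/C(C)=C/I)C(C)(C)C[C@H](O)C1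
F5 | step 8 | (E)-5-iodo-4-methylpent-4-en-1-ol | OCCC/C(C)=C/I
F6 | step 8 | (4E,6E)-4-methyl-7-(tributylstannyl)hepta-4,6-dien-1-ol | OCCC/C(C)=C/C=C/[Sn](CCCC)(CCCC)CCCC
F7 | step 2 | (1R,5R)-4-hydrazinylidene-3,3,5-trimethylcyclohexan-1-ol | NN=C1C(C)(C)C[C@H](O)C[C@H]1C
F8 | step 2 | (1R)-4-iodo-3,5,5-trimethylcyclohex-3-en-1-ol | CC1=C(I)C(C)(C)C[C@H](O)C1
F9 | step 2 | buta-1,3-diyn-1-yl(trimethyl)silane | C#CC#C[Si](C)(C)C
F10 | step 2 | (1R)-3,5,5-trimethyl-4-[4-(trimethylsilyl)buta-1,3-diyn-1-yl]cyclohex-3-en-1-ol | CC1=C(C#CC#C[Si](C)(C)C)C(C)(C)C[C@H](O)C1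
A1 | direct plan | (1R)-3,5,5-trimethyl-4-(trifluoromethylsulfonyloxy)cyclohex-3-en-1-yl pivalate | CC1=C(OS(=O)(=O)C(F)(F)F)C(C)(C)C[C@H](OC(=O)C(C)(C)C)C1
A2 | direct plan | (E)-3-methylpent-2-en-4-yn-1-ol | C#C/C(C)=C/CO
A3 | direct plan | (1R)-4-[(E)-5-hydroxy-3-methylpent-3-en-1-yn-1-yl]-3,5,5-trimethylcyclohex-3-en-1-yl pivalate | CC1=C(C#C/C(C)=C/CO)C(C)(C)C[C@H](OC(=O)C(C)(C)C)C1
A4 | direct plan | tributyl{(E)-3-methyl-5-[(4R)-2,6,6-trimethyl-4-(pivaloyloxy)cyclohex-1-en-1-yl]pent-2-en-4-yn-1-yl}phosphonium bromide | CC1=C(C#C/C(C)=C/C[P+](CCCC)(CCCC)CCCC)C(C)(C)C[C@H](OC(=O)C(C)(C)C)C1.[Br-]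
A5 | direct plan | methyl (4E,6E,8E)-4,9-dimethyl-10-oxodeca-4,6,8-trienoate | COC(=O)CC/C(C)=C/C=C/C=C(\C)C=O
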